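The numbers in the tables stem from a simulated flask for an exercise; scatter was added.

**The question.** Which form holds most of the substrate after 6.0 min, 12 min and 25 min, when substrate at 0.40 M meets partner at 0.360 M? I look for the moment at which the lead changes hands.

| setting | Friday's | Thursday's | summer | dawn | spring |
|---|---|---|---|---|---|
| substrate | 0.20 M | 0.30 M | 0.40 M | 0.40 M | 0.40 M |
| partner | 0.36 M | 0.36 M | 0.360 M | 0.360 M | 0.360 M |
| remark | run made earlier | run made earlier |  |  |  |
| time |  |  | 6.0 min | 25 min | 12 min |

| run | time / min | intermediate D / % | product / % | intermediate A / % | intermediate B / % | substrate / % |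
|---|---|---|---|---|---|---|
| Friday's | 0.667 | 1.7 | 0 | 49.9 | 0.9 | 42.9 |
| Friday's | 2.00 | 8.5 | 2.0 | 67.1 | 7.1 | 8.2 |
| Friday's | 3.00 | 15.9 | 5.7 | 62.9 | 9.1 | 2.1 |
| Friday's | 5.00 | 25.9 | 11.9 | 50.8 | 8.2 | 0 |
| Friday's | 8.00 | 33.2 | 20.4 | 35.8 | 5.2 | 0 |
| Thursday's | 0.667 | 2.5 | 0.5 | 51.1 | 0.4 | 44.4 |
| Thursday's | 2.00 | 9.4 | 3.5 | 70.7 | 6.6 | 9.7 |
| Thursday's | 3.00 | 15.6 | 7.3 | 63.9 | 8.4 | 3.0 |
| Thursday's | 5.00 | 24.6 | 12.1 | 51.8 | 9.4 | 1.4 |
| Thursday's | 8.00 | 33.5 | 17.5 | 37.3 | 5.3 | 0 |

(each reading ± 1 percentage point)

- which of these there is most of at the end, counted by the substrate in it, summer (intermediate A / product / intermediate D / intermediate B)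
- which of these there is most of at the end, counted by the substrate in it, dawn (intermediate A / product / intermediate D / intermediate B)
- which of these there is most of at the end, counted by the substrate in it, spring (intermediate A / product / intermediate D / intermediate B)
- amount of the one of these that there is most of at the end, in percent of the substrate charged, summer
- amount of the one of these that there is most of at the end, in percent of the substrate charged, dawn
- amount of the one of these that there is most of at the end, in percent of the substrate charged, spring

- a reading of substrate is of its free form alone

**A puzzle.** Substrate first becomes intermediate A, and intermediate D, intermediate B and product then grow. Thursday's flask was charged with 0.30 M of substrate and Friday's with 0.20 M, yet at 8.00 min the ratio of intermediate D to intermediate A reads 0.927 in Friday's run and 0.898 in Thursday's. How can the charge change and the ratio stay?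

**Clearing it.** Both flasks hold the same partner charge, but partner is not among the readings, so I cannot say how far it falls in either flask. I therefore look at a second time: at 5.00 min the ratio reads 0.510 in Friday's run and 0.475 in Thursday's. Each reading carries a scatter of 1 percentage point, so I take the ratio at a given time as unchanged between these two charges. Carrying it over to 0.40 M is an assumption of mine, not something these runs show.

**The even point.** Equal shares make the natural zero, where the logarithm of the ratio vanishes. Pooling both runs, the ratio reads 0.492 at 5.00 min and 0.912 at 8.00 min, so its logarithm climbs by 0.206 min⁻¹. It reaches zero at 8.45 min, a reading with the scatter of the runs. I call this moment, when intermediate D holds as much substrate as intermediate A, the crossing time.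

**My commitment.** Summer is read earlier than the crossing, so I expect intermediate A to lead. Spring is read later, so I expect intermediate D to lead. At 8.00 min intermediate D stood above product in Friday's run and in Thursday's, so I keep it first at dawn too, and this is my weakest step.

**The result.** The forecast names intermediate A at 45% for summer, intermediate D at 39% for spring and, parting from me, product at 46% for dawn, holding that intermediate D “leaks slowly to product”. The flasks give intermediate A at 47.1% in summer, intermediate D at 41.3% in spring and intermediate D at 46.6% at dawn, where product stands lower at 27.9%.

    partner + intermediate B → product (k = 1.20 M⁻¹ min⁻¹)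
    partner + intermediate A ⇌ intermediate B (K = 1.20 M⁻¹, k = 0.310 M⁻¹ min⁻¹)
    substrate → intermediate A (k = 1.20 min⁻¹)
    intermediate A ⇌ intermediate D (K = 2.20, k = 0.0980 min⁻¹)
    substrate ⇌ intermediate C (K = 0.720, k = 0.0650 min⁻¹)
    intermediate C ⇌ intermediate E (K = 2.60, k = 0.0590 min⁻¹)

**Once more.** Summer and spring fall on the sides of the 8.45 min crossing that I expected. The spring recipe read at 3.0 min lies earlier than the crossing, and there intermediate A holds 64.0% against 15.8% in intermediate D.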